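(The rate constants were chosen freely; the result is computed.)

Which way of charging this flask ends the hour with the highest Tgt: Sub fed on Monday's, nothing fed on Friday's, or Sub2 fed on Sunday's?

| setting | Monday's | Friday's | Sunday's |
|---|---|---|---|
| Sub | 15 mM (fed, over 40 min) | 15 mM | 15 mM |
| Sub2 | 1.30 equiv | 1.30 equiv | 1.30 equiv (fed, over 40 min) |
| Ctl | 8.2 × 10⁻⁴ mol% | 8.2 × 10⁻⁴ mol% | 8.2 × 10⁻⁴ mol% |
| Tsp | 0.15 µM | 0.15 µM | 0.15 µM |
| time | 1.0 h | 1.0 h | 1.0 h |
| remark | all else is in the flask from the start; the feed brings no volume worth counting | everything together at the start | all else is in the flask from the start; the feed brings no volume worth counting |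

    Int2 → Ctl + Tgt (k1 = 2300 min⁻¹)
    Sub + Ctl ⇌ Int (K2 = 2800 M⁻¹, k2 = 5.3 × 10⁵ M⁻¹ s⁻¹)
    Sub2 + Int ⇌ Int2 (K3 = 43 M⁻¹, k3 = 27000 M⁻¹ s⁻¹)
    Tgt + Ctl ⇌ Ofp + Ctl, rate k4*[Ctl]*[Tgt] forward; the back reaction follows from the equilibrium constant (K4 = 0.34, k4 = 3.1 × 10⁵ M⁻¹ min⁻¹)
    Ctl + Tsp → Zet (k5 = 42000 M⁻¹ s⁻¹)

* the flask that comes out highest in amount of Tgt, in percent of the Sub charged, or "all alike" when all lie within 1.5 percentage points (Monday's / Friday's / Sunday's / all alike)
* Tgt at the end, in percent of the Sub charged, Monday's
* Tgt at the end, in percent of the Sub charged, Friday's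
* Tgt at the end, in percent of the Sub charged, Sunday's

Two chemists differ. The first counts heads: Tsp stands at 0.15 µM against 0.123 µM of Ctl, more poison than catalyst. Bare Ctl is captured at 0.378 min⁻¹, a half-life of 1.83 min, so on this view the catalyst is lost within minutes whichever way the flask is charged.

The second chemist, whose reckoning I share, works with the fraction of catalyst left, and notes that Tsp takes Ctl, not Int or Int2. Int2 sheds Sub2 at 37700 min⁻¹ and Int sheds Sub at 11400 min⁻¹, both faster than Int2 goes on at 2300 min⁻¹, so I take the bound forms to stand near equilibrium with Ctl, a pre-equilibrium. The bare part of the live catalyst is then one over one plus the Sub term times one plus the Sub2 term, these terms being 42 and 0.84 at Friday's start. That gives 1.28%, the exposed share, the part of the live catalyst standing as bare Ctl.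

With the share and Tsp held steady, the fraction left falls as the exponential of minus capture rate times exposed share times time, so over 1.0 h Friday's keeps 74.8%.

On Monday's, Sub arrives at 0.375 mM min⁻¹ onto bare catalyst, so the share starts high and falls as one over one plus a constant times time. Counting no Sub as used and taking the Sub2 term as on Friday's, that constant is 1.93 min⁻¹. Integrating over the feed with Tsp held steady leaves 42.6% at its end, less than Friday's keeps over its whole hour.

If Tgt goes with these two fractions, the first taken at the end of the feed and the second at the end of the hour, Monday's ends at about 0.569 of Friday's. The reckoning goes that far, a crude ratio and no yield.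

The forecast takes the second side with Friday's on top, at 24.5% for Monday's, 36.5% for Friday's and 25% for Sunday's, holding that “Everything-at-once keeps Ctl bound from the start”, and its Monday-to-Friday ratio of 0.671 is higher than mine.

The simulation gives Friday's highest, with 21.6% on Monday's, 36.3% on Friday's and 25.6% on Sunday's, a Monday-to-Friday ratio of 0.595, so Friday's stands above Monday's, the order the second chemist held. The first chemist's count has its ground in the long run: after 10.0 h, Friday's holds 98.8% of its catalyst as Zet.

The half-life that the exposed share gives Friday's start, 2.39 h, is longer than the hour, and the catalyst outside Zet reads 67.4% on Friday's after 1.00 h, against the 74.8% reckoned with the starting share held, and 44.7% on Monday's at the end of the feed, against the reckoned 42.6%. On Sunday's, Sub2 is absent at the start, so with the same Sub term the share begins at 2.33%, a half-life of 1.31 h, and after 1.00 h the catalyst outside Zet in that flask reads 68.0%.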